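## Retrosynthetic overview

- Both trimethylcyclohexene rings and the all-E polyene are bought intact as β-carotene (1); no ring is formed in the route.
- C3–O bond: (3R)-β-cryptoxanthin (2) comes from 1 by one site- and enantioselective enzymatic C3–H hydroxylation, which is the new step and sets the only stereocentre.
- Ester C–O bond: palmitoleic acid (3), as its chloride (4), acylates 2 to give the target (5); the Z-alkene comes with 3.

Assumption: bulk synthetic all-E-β-carotene and (9Z)-palmitoleic acid count as cheap commercial starting materials; all carotenoid work is done in the dark under argon.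

## Route

Step 1
Reactants: 1 all-E-β,β-carotene (β-carotene)
Product: 2 (3R)-β,β-caroten-3-ol ((3R)-β-cryptoxanthin)
Conditions: engineered CYP175A1–reductase fusion (cat., channel-mouth variant), NADP+ (cat.), NADP-dependent ADH/i-PrOH (cofactor recycling), air, Tween 80 micelles, KPi pH 7.5, 45 °C, dark; stopped at ca. 40% conversion, 1 recovered by chromatography
Reagents that add atoms: dioxygen, O=O
Why: Proposed new method: the P450 oxo-iron(IV) porphyrin radical cation abstracts the 3-pro-R hydrogen of the β-ring that the long hydrophobic channel holds over the heme, and OH rebound with retention sets (3R), so the unactivated C3–H is reached by positioning while the weaker allylic C4–H and the polyene stay out of reach; the new part is the catalyst design, an isolated, reductase-fused thermostable variant whose narrowed hydrophobic channel mouth disfavours the 3-hydroxy ring of 2 as the distal anchor, run to partial conversion so that only one ring reacts; closest known reaction type: P450 rebound C–H hydroxylation, specifically the native bacterial β-carotene 3,3'-hydroxylases that hydroxylate both rings in cells to give zeaxanthin via 2.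

Step 2
Reactants: 3 (9Z)-hexadec-9-enoic acid (palmitoleic acid)
Product: 4 (9Z)-hexadec-9-enoyl chloride
Conditions: (COCl)2 (1.3 equiv), DMF (cat.), CH2Cl2, 0 °C to rt, 2 h; concentrated and used crude
Reagents that add atoms: oxalyl chloride, ClC(=O)C(=O)Cl
Why: DMF-catalysed acid chloride formation (Vilsmeier-type activation) gives only gaseous by-products and leaves the isolated Z-alkene untouched at 0–20 °C; a separately made acyl chloride is preferred to in-situ carbodiimide coupling because urea by-products are hard to remove from the oily, light- and acid-sensitive carotenoid ester.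

Step 3
Reactants: 2 (3R)-β-cryptoxanthin; 4 (9Z)-hexadec-9-enoyl chloride (1.5 equiv)
Product: 5 (3R)-β,β-caroten-3-yl (9Z)-hexadec-9-enoate (target, CNP0382087.1)
Conditions: pyridine (5 equiv), DMAP (0.1 equiv), CH2Cl2, 0 °C to rt, Ar, dark; cold NaHCO3 wash, chromatography on deactivated silica
Reagents that add atoms: none
Why: DMAP-catalysed O-acylation (nucleophilic acyl substitution) of the unhindered secondary 3-OH breaks only the O–H bond, so (3R) is retained, and the base-buffered, oxygen-free conditions leave the all-E polyene and the Z-alkene unchanged.

## Compound list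

1 | all-E-β,β-carotene (β-carotene) | CC1=C(/C=C/C(C)=C/C=C/C(C)=C/C=C/C=C(C)/C=C/C=C(C)/C=C/C2=C(C)CCCC2(C)C)C(C)(C)CCC1 | starting material
2 | (3R)-β,β-caroten-3-ol ((3R)-β-cryptoxanthin) | O[C@@H]1CC(C)=C(/C=C/C(C)=C/C=C/C(C)=C/C=C/C=C(C)/C=C/C=C(C)/C=C/C2=C(C)CCCC2(C)C)C(C)(C)C1 | intermediate
3 | (9Z)-hexadec-9-enoic acid (palmitoleic acid) | CCCCCC/C=C\CCCCCCCC(=O)O | starting material
4 | (9Z)-hexadec-9-enoyl chloride | CCCCCC/C=C\CCCCCCCC(=O)Cl | intermediate
5 | (3R)-β,β-caroten-3-yl (9Z)-hexadec-9-enoate | CCCCCC/C=C\CCCCCCCC(=O)O[C@@H]1CC(C)=C(/C=C/C(C)=C/C=C/C(C)=C/C=C/C=C(C)/C=C/C=C(C)/C=C/C2=C(C)CCCC2(C)C)C(C)(C)C1 | target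

## Step count and risk

Total step count: 3. Longest linear sequence: 2 steps (1 → 2 → 5, steps 1 and 3); step 2 is a one-step side branch.

The three steps most likely to fail, most risky first:

**Step 1 (the proposed new hydroxylation).** The risks are low turnover on a water-insoluble C40 substrate, over-hydroxylation to zeaxanthin, and failure of the engineered mono-selectivity. Without any engineered bias, statistics alone predict about 35% of 2 per pass at 40% conversion. The fallback uses known chemistry and replaces the C–H oxidation by a partial synthesis in which the C3–O bond and its (3R) configuration are bought ready-made. It cannot set out from a numbered compound, because no known reaction turns 1 into 2. Bought (3R,3'R,6'R)-lutein F1 takes the place of 1, and the fallback comes back to the route at 2. F1 is dehydrated at its allylic 3'-OH with dilute H2SO4 in 1-propanol/water at reflux, where the first-formed anhydroluteins equilibrate to (3R)-3',4'-didehydro-β,β-caroten-3-ol (anhydrolutein III) F2. The terminal cis-disubstituted 3',4'-double bond of F2 is then hydrogenated selectively (H2, 1 atm, Pt/Al2O3, EtOAc, rt) to give 2. The hydrogenation must precede the esterification, because it would also reduce the Z-alkene of the acyl chain.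

**Step 3 (acylation).** The risks are E/Z isomerisation or degradation of the polyene by traces of HCl or pyridinium chloride, and incomplete acylation. The fallback is a neutral enzymatic transesterification; it sets out from 3 and 2 and comes back to the route at 5. Acid 3 is transvinylated with excess vinyl acetate (Pd(OAc)2 cat., KOH cat., 40 °C) to vinyl (9Z)-hexadec-9-enoate F4. F4 then acylates 2 over immobilised Candida antarctica lipase B (toluene, 45 °C, 4 Å sieves) to give 5 without acid or base.

**Step 2 (acid chloride).** The risks are partial Z-to-E isomerisation or HCl addition at the alkene, and hydrolysis of the crude chloride. The fallback avoids any acyl chloride; it sets out from 3 and comes back to the route at 5. Acid 3 is condensed with DCC (0.5 equiv, CH2Cl2, 0 °C to rt) to (9Z)-hexadec-9-enoic anhydride F3, and the urea is filtered off. F3 acylates 2 (DMAP cat., Et3N, CH2Cl2, rt) to give 5, and the released equivalent of 3 is recovered.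

## Further compounds

F1 | step 1 | (3R,3'R,6'R)-β,ε-carotene-3,3'-diol (lutein; bought starting material of the fallback) | O[C@@H]1CC(C)=C(/C=C/C(C)=C/C=C/C(C)=C/C=C/C=C(C)/C=C/C=C(C)/C=C/[C@H]2C(C)=C[C@H](O)CC2(C)C)C(C)(C)C1
F2 | step 1 | (3R)-3',4'-didehydro-β,β-caroten-3-ol (anhydrolutein III) | O[C@@H]1CC(C)=C(/C=C/C(C)=C/C=C/C(C)=C/C=C/C=C(C)/C=C/C=C(C)/C=C/C2=C(C)C=CCC2(C)C)C(C)(C)C1
F3 | step 2 | (9Z)-hexadec-9-enoic anhydride | CCCCCC/C=C\CCCCCCCC(=O)OC(=O)CCCCCCC/C=C\CCCCCC
F4 | step 3 | vinyl (9Z)-hexadec-9-enoate | CCCCCC/C=C\CCCCCCCC(=O)OC=C
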